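**Retrosynthetic overview** (labdane numbering)
1. The target is isocupressic acid 15-oleate. The last steps free the C19 acid from its 2-(trimethylsilyl)ethyl ester, make C8=C17 by methylenation of an 8-ketone, and acylate the C15 alcohol with oleic acid.
2. The C4 quaternary centre comes from dissolving-metal reductive methylation of a ring A Δ3 ester; the methyl enters the α face, so the ester ends axial (C19).
3. Key disconnection: both rings from an open chain in one operation. Hydrogen-atom transfer makes a C10 tertiary radical, 6-exo addition to the acrylate carbon C5 closes ring B (C5–C10), and the resulting C4 ester enolate closes ring A by aldol addition to the C3 aldehyde (C3–C4).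
4. Enabling feature: C4 of ring A is the α-carbon and C5 the β-carbon of the C19 carboxyl, and the ring-fusion carbon C10 carries the C20 methyl. C10 can therefore be born as a tertiary radical from a C10=C20 methylene, with C5 as its polarity-matched acceptor and C4 as the enolate that attacks C3.
5. The open-chain precursor comes from an Evans syn aldol (C8–C9, sets C9), Weinreb ketone synthesis plus methylenation (C10=C20), and cross-metathesis (C4=C5). Ring order: B, then A.

Key step: step 15

Assumption: names of cyclic compounds use labdane numbering (normal series: 5α-H, 9α-H, 10β-CH3); the C3/C4 configuration drawn for 28 is the expected major one and is erased in steps 16 and 17.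

Step 1
Reactants: 1 ethyl but-2-ynoate; 2 but-3-enylmagnesium bromide
Product: 4 ethyl (E)-3-methylhepta-2,6-dienoate, via alkenylcopper adduct 3 (not isolated)
Conditions: CuBr·SMe2, THF, −78 °C; then 1, −78 °C; MeOH quench at −78 °C
Reagents that add atoms: none
Why: syn-carbocupration of the alkynoate by the Grignard-derived organocopper and stereoretentive protonolysis at low temperature should place the new chain cis to H and so give the E β-methyl enoate.

Step 2
Reactants: 4 ethyl (E)-3-methylhepta-2,6-dienoate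
Product: 5 (E)-3-methylhepta-2,6-dien-1-ol
Conditions: i-Bu2AlH, CH2Cl2, −78 → 0 °C; aqueous KNaC4H4O6 work-up
Reagents that add atoms: none
Why: 1,2-reduction of the conjugated ester by the aluminium hydride should give the allylic alcohol without touching either alkene.

Step 3
Reactants: 5 (E)-3-methylhepta-2,6-dien-1-ol
Product: 6 (E)-3-methyl-1-(triisopropylsilyloxy)hepta-2,6-diene
Conditions: TIPSCl, imidazole, CH2Cl2, rt
Reagents that add atoms: triisopropylsilyl chloride, CC(C)[Si](Cl)(C(C)C)C(C)C
Why: silylation of the primary alcohol; the triisopropylsilyl ether is chosen because it should survive the acid of step 14 and the dissolving metal of step 17.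

Step 4
Reactants: 6 (E)-3-methyl-1-(triisopropylsilyloxy)hepta-2,6-diene
Product: 8 (E)-5-methyl-7-(triisopropylsilyloxy)hept-5-en-1-ol, via B-alkyl-9-BBN adduct 7 (not isolated)
Conditions: 9-BBN, THF, 0 °C → rt; then NaOH, H2O2, 0 °C
Reagents that add atoms: hydrogen peroxide, OO
Why: anti-Markovnikov hydroboration–oxidation with a bulky borane should react only at the monosubstituted alkene and leave the trisubstituted one.

Step 5
Reactants: 8 (E)-5-methyl-7-(triisopropylsilyloxy)hept-5-en-1-ol
Product: 9 (E)-5-methyl-7-(triisopropylsilyloxy)hept-5-enoic acid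
Conditions: TEMPO (cat.), PhI(OAc)2, MeCN/H2O, rt
Reagents that add atoms: water, O
Why: oxoammonium-catalysed oxidation should take the primary alcohol through the aldehyde hydrate to the acid while the silyl ether and the alkene are left alone.

Step 6
Reactants: 9 (E)-5-methyl-7-(triisopropylsilyloxy)hept-5-enoic acid; 10 (S)-4-benzyloxazolidin-2-one
Product: 12 (S)-4-benzyl-3-[(E)-5-methyl-7-(triisopropylsilyloxy)hept-5-enoyl]oxazolidin-2-one, via mixed pivalic anhydride 11 (not isolated)
Conditions: PivCl, Et3N, THF, −20 °C; then 10, LiCl, −20 °C → rt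
Reagents that add atoms: none
Why: N-acylation of the oxazolidinone through the mixed anhydride should occur at the less hindered acyl group.

Step 7
Reactants: 13 acryloyl chloride; 14 2-(trimethylsilyl)ethanol
Product: 15 2-(trimethylsilyl)ethyl acrylate
Conditions: Et3N, CH2Cl2, 0 °C
Reagents that add atoms: none
Why: simple acylation of the alcohol by the acid chloride gives the fluoride-cleavable acrylate needed for step 12.

Step 8
Reactants: 12 (S)-4-benzyl-3-[(E)-5-methyl-7-(triisopropylsilyloxy)hept-5-enoyl]oxazolidin-2-one; 16 pent-4-enal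
Product: 18 (S)-4-benzyl-3-[(2S,3R)-3-hydroxy-2-[(E)-3-methyl-5-(triisopropylsilyloxy)pent-3-enyl]hept-6-enoyl]oxazolidin-2-one, via Z-boron enolate 17 (not isolated)
Conditions: Bu2BOTf, i-Pr2NEt, CH2Cl2, −78 → 0 °C; then 16, −78 → 0 °C; pH 7 buffer, MeOH, H2O2
Reagents that add atoms: none
Why: Evans syn aldol; the Z-boron enolate should react through a Zimmerman–Traxler chair on the face away from the benzyl group, which sets C9 (S) and C8 (R) in the syn relationship.

Step 9
Reactants: 18 aldol adduct
Product: 19 (2S,3R)-3-hydroxy-N-methoxy-N-methyl-2-[(E)-3-methyl-5-(triisopropylsilyloxy)pent-3-enyl]hept-6-enamide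
Conditions: MeONHMe·HCl, AlMe3, CH2Cl2, −10 → 0 °C
Reagents that add atoms: N,O-dimethylhydroxylamine hydrochloride, CNOC.Cl
Why: transamidation by the aluminium amide, helped by the free β-hydroxyl, should release the auxiliary and give the Weinreb amide without epimerisation.

Step 10
Reactants: 19 Weinreb amide
Product: 20 (2S,3R)-3-(tert-butyldimethylsilyloxy)-N-methoxy-N-methyl-2-[(E)-3-methyl-5-(triisopropylsilyloxy)pent-3-enyl]hept-6-enamide
Conditions: TBSOTf, 2,6-lutidine, CH2Cl2, 0 °C
Reagents that add atoms: tert-butyldimethylsilyl triflate, CC(C)(C)[Si](C)(C)OS(=O)(=O)C(F)(F)F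
Why: silyl triflate silylation should protect the hindered secondary C8 alcohol before the organometallic step.

Step 11
Reactants: 20 silylated Weinreb amide; 21 [2-(1,3-dioxolan-2-yl)ethyl]magnesium bromide
Product: 22 (4S,5R)-5-(tert-butyldimethylsilyloxy)-1-(1,3-dioxolan-2-yl)-4-[(E)-3-methyl-5-(triisopropylsilyloxy)pent-3-enyl]non-8-en-3-one
Conditions: THF, 0 °C → rt; aqueous NH4Cl
Reagents that add atoms: none
Why: Grignard addition to the Weinreb amide should stop at the chelated tetrahedral intermediate and give the C10 ketone carrying C1–C3 as a masked aldehyde.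

Step 12
Reactants: 22 ketone; 15 2-(trimethylsilyl)ethyl acrylate
Product: 23 2-(trimethylsilyl)ethyl (2E,6R,7S)-6-(tert-butyldimethylsilyloxy)-10-(1,3-dioxolan-2-yl)-7-[(E)-3-methyl-5-(triisopropylsilyloxy)pent-3-enyl]-8-oxodec-2-enoate
Conditions: second-generation Hoveyda–Grubbs catalyst RuCl2(=CH-2-(i-PrO)C6H4)(H2IMes) (5 mol %), 15 (3 equiv), CH2Cl2, 40 °C
Reagents that add atoms: none
Why: olefin cross-metathesis of the terminal alkene with the acrylate should give the E enoate, the trisubstituted alkene being inert; it is run before step 13 so that no ring-closing metathesis partner is present.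

Step 13
Reactants: 23 keto enoate
Product: 24 2-(trimethylsilyl)ethyl (2E,6R,7R)-6-(tert-butyldimethylsilyloxy)-10-(1,3-dioxolan-2-yl)-8-methylidene-7-[(E)-3-methyl-5-(triisopropylsilyloxy)pent-3-enyl]dec-2-enoate
Conditions: Zn, CH2Br2, TiCl4, THF/CH2Cl2, 0 °C → rt
Reagents that add atoms: dibromomethane, BrCBr
Why: Takai–Lombardo methylenation is non-basic and should convert the ketone to the 1,1-disubstituted alkene without epimerising C9, eliminating the β-silyloxy group or touching the ester.

Step 14
Reactants: 24 methylidene acetal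
Product: 25 2-(trimethylsilyl)ethyl (2E,6R,7R)-6-(tert-butyldimethylsilyloxy)-8-methylidene-7-[(E)-3-methyl-5-(triisopropylsilyloxy)pent-3-enyl]-11-oxoundec-2-enoate
Conditions: PPTS, acetone/H2O (9:1), 55 °C
Reagents that add atoms: water, O
Why: mild acid-catalysed acetal hydrolysis should unmask the C3 aldehyde while the triisopropylsilyl ether and the hindered secondary silyl ether persist.

Step 15
Reactants: 25 open-chain aldehyde
Product: 28 2-(trimethylsilyl)ethyl 8α-(tert-butyldimethylsilyloxy)-3β-hydroxy-15-(triisopropylsilyloxy)-17,19-dinorlabd-13E-en-18-oate, via C10 tertiary radical 26 (not isolated), via ring B ester enolate 27 (not isolated)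
Conditions: Fe(acac)3 (30 mol %), PhSiH3, EtOH/(CH2OH)2 (5:1), 0 °C → rt
Reagents that add atoms: none
Why: Fe(acac)3/PhSiH3 forms an iron hydride that delivers H• to the CH2 terminus of the C10=C20 alkene (Mukaiyama-type hydrogen-atom transfer); the nucleophilic tertiary C10 radical 26 adds to the electron-poor acrylate carbon C5, the α-ester radical is reduced by divalent iron to enolate 27 (radical–polar crossover), and C4 of 27 adds to the C3 aldehyde. The closest known reaction types are the iron-hydride reductive olefin coupling (hydrogen-atom-transfer Giese addition) and the hydrogen-atom-transfer-initiated radical–polar crossover annulation in which the Giese enolate is trapped by an intramolecular aldol reaction. Ring B closes 6-exo-trig (C5–C10) and ring A closes as a 6-(enolexo)-exo-trig aldol addition (C3–C4). C5 and C10 are set in the chair transition state of the first closure under control of C9: the side chain and the C8 silyloxy group sit equatorial, the acrylate arm equatorial, and the C1–C3 arm pseudo-equatorial because an axial three-carbon arm flanked by the equatorial groups on C9 and C5 has no rotamer free of syn-pentane strain, so the C20 methyl becomes axial (β) and H-5 α (trans fusion); C3 and C4 arise in a chelated chair aldol transition state and are erased in steps 16 and 17, so their configuration is inconsequential. The step needs hydrogen-atom transfer only at the 1,1-disubstituted alkene and radical attack only at C5: the first should follow from the higher reactivity of 1,1-disubstituted over trisubstituted and conjugated alkenes, the second from polarity matching with the only electron-poor alkene and from the slow 5-exo attack on the fully substituted C13.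

Step 16
Reactants: 28 β-hydroxy ester
Product: 30 2-(trimethylsilyl)ethyl 8α-(tert-butyldimethylsilyloxy)-15-(triisopropylsilyloxy)-17,19-dinorlabda-3,13E-dien-18-oate, via C3 mesylate 29 (not isolated)
Conditions: MsCl, Et3N, CH2Cl2, 0 °C; then DBU, rt → 40 °C
Reagents that add atoms: none
Why: mesylation and E1cB elimination through the acidic C4–H should give the conjugated Δ3 ester from any C3/C4 epimer of 28.

Step 17
Reactants: 30 Δ3 ester
Product: 32 2-(trimethylsilyl)ethyl 8α-(tert-butyldimethylsilyloxy)-15-(triisopropylsilyloxy)-17-norlabd-13E-en-19-oate, via lithium ester enolate 31 (not isolated)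
Conditions: Li, NH3(l)/THF, t-BuOH (1 equiv), −78 °C; isoprene; then MeI, −78 → −33 °C
Reagents that add atoms: iodomethane, CI
Why: dissolving-metal conjugate reduction gives the C4 ester enolate, and this reductive alkylation should methylate it from the equatorial α face, opposite the axial C10 methyl, so that the methyl is 4α and the ester axial (C19).

Step 18
Reactants: 32 bis-silyl ether
Product: 33 2-(trimethylsilyl)ethyl 8α,15-dihydroxy-17-norlabd-13E-en-19-oate
Conditions: HF·pyridine, pyridine, THF, 0 °C → rt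
Reagents that add atoms: none
Why: buffered HF should cleave both silyl ethers while the 2-(trimethylsilyl)ethyl ester, which needs basic fluoride, should remain.

Step 19
Reactants: 33 diol; 34 oleic acid
Product: 35 2-(trimethylsilyl)ethyl 8α-hydroxy-15-[(Z)-octadec-9-enoyloxy]-17-norlabd-13E-en-19-oate
Conditions: EDC·HCl, DMAP (10 mol %), CH2Cl2, 0 °C
Reagents that add atoms: none
Why: Steglich esterification should acylate the primary allylic alcohol much faster than the hindered secondary C8 alcohol.

Step 20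
Reactants: 35 hydroxy oleate
Product: 36 2-(trimethylsilyl)ethyl 15-[(Z)-octadec-9-enoyloxy]-8-oxo-17-norlabd-13E-en-19-oate
Conditions: Dess–Martin periodinane, CH2Cl2, rt
Reagents that add atoms: none
Why: hypervalent-iodine oxidation of the secondary alcohol is neutral and should not affect the alkenes or esters; the equatorial C9 side chain is also the thermodynamic arrangement next to the ketone.

Step 21
Reactants: 36 8-ketone
Product: 37 2-(trimethylsilyl)ethyl 15-[(Z)-octadec-9-enoyloxy]labda-8(17),13E-dien-19-oate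
Conditions: Zn, CH2Br2, TiCl4, THF/CH2Cl2, 0 °C → rt
Reagents that add atoms: dibromomethane, BrCBr
Why: Takai–Lombardo methylenation is chemoselective for the ketone over both esters and should install the exocyclic C8=C17 alkene without base.

Step 22
Reactants: 37 2-(trimethylsilyl)ethyl ester
Product: 38 15-[(Z)-octadec-9-enoyloxy]labda-8(17),13E-dien-19-oic acid (4S,5R,9S,10R; the target)
Conditions: Bu4NF, THF, 0 °C → rt; aqueous NH4Cl
Reagents that add atoms: none
Why: fluoride attacks silicon and fragments the 2-(trimethylsilyl)ethyl ester, so the hindered axial acid should be released without any attack at a carbonyl and the oleate should stay in place.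

**Compound list**
1 | ethyl but-2-ynoate | CCOC(=O)C#CC | starting material
2 | but-3-enylmagnesium bromide | C=CCC[Mg]Br | starting material
3 | ethyl (Z)-2-cuprio-3-methylhepta-2,6-dienoate (alkenylcopper adduct, not isolated) | CCOC(=O)/C([Cu])=C(\C)CCC=C | intermediate
4 | ethyl (E)-3-methylhepta-2,6-dienoate | CCOC(=O)/C=C(\C)CCC=C | intermediate
5 | (E)-3-methylhepta-2,6-dien-1-ol | OC/C=C(\C)CCC=C | intermediate
6 | (E)-3-methyl-1-(triisopropylsilyloxy)hepta-2,6-diene | CC(C)[Si](OC/C=C(\C)CCC=C)(C(C)C)C(C)C | intermediate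
7 | B-alkyl-9-BBN adduct of 6 (not isolated) | CC(C)[Si](OC/C=C(\C)CCCCB1C2CCCC1CCC2)(C(C)C)C(C)C | intermediate
8 | (E)-5-methyl-7-(triisopropylsilyloxy)hept-5-en-1-ol | OCCCC/C(C)=C/CO[Si](C(C)C)(C(C)C)C(C)C | intermediate
9 | (E)-5-methyl-7-(triisopropylsilyloxy)hept-5-enoic acid | OC(=O)CCC/C(C)=C/CO[Si](C(C)C)(C(C)C)C(C)C | intermediate
10 | (S)-4-benzyloxazolidin-2-one | O=C1N[C@@H](Cc2ccccc2)CO1 | starting material
11 | mixed pivalic anhydride of 9 (not isolated) | CC(C)(C)C(=O)OC(=O)CCC/C(C)=C/CO[Si](C(C)C)(C(C)C)C(C)C | intermediate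
12 | (S)-4-benzyl-3-[(E)-5-methyl-7-(triisopropylsilyloxy)hept-5-enoyl]oxazolidin-2-one | O=C(CCC/C(C)=C/CO[Si](C(C)C)(C(C)C)C(C)C)N1[C@@H](Cc2ccccc2)COC1=O | intermediate
13 | acryloyl chloride | C=CC(=O)Cl | starting material
14 | 2-(trimethylsilyl)ethanol | C[Si](C)(C)CCO | starting material
15 | 2-(trimethylsilyl)ethyl acrylate | C=CC(=O)OCC[Si](C)(C)C | intermediate
16 | pent-4-enal | C=CCCC=O | starting material
17 | Z-dibutylboron enolate of 12 (not isolated) | CCCCB(CCCC)O/C(=C\CC/C(C)=C/CO[Si](C(C)C)(C(C)C)C(C)C)N1[C@@H](Cc2ccccc2)COC1=O | intermediate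
18 | (S)-4-benzyl-3-[(2S,3R)-3-hydroxy-2-[(E)-3-methyl-5-(triisopropylsilyloxy)pent-3-enyl]hept-6-enoyl]oxazolidin-2-one | O=C([C@@H](CC/C(C)=C/CO[Si](C(C)C)(C(C)C)C(C)C)[C@H](O)CCC=C)N1[C@@H](Cc2ccccc2)COC1=O | intermediate
19 | (2S,3R)-3-hydroxy-N-methoxy-N-methyl-2-[(E)-3-methyl-5-(triisopropylsilyloxy)pent-3-enyl]hept-6-enamide | CON(C)C(=O)[C@@H](CC/C(C)=C/CO[Si](C(C)C)(C(C)C)C(C)C)[C@H](O)CCC=C | intermediate
20 | (2S,3R)-3-(tert-butyldimethylsilyloxy)-N-methoxy-N-methyl-2-[(E)-3-methyl-5-(triisopropylsilyloxy)pent-3-enyl]hept-6-enamide | CON(C)C(=O)[C@@H](CC/C(C)=C/CO[Si](C(C)C)(C(C)C)C(C)C)[C@H](O[Si](C)(C)C(C)(C)C)CCC=C | intermediate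
21 | [2-(1,3-dioxolan-2-yl)ethyl]magnesium bromide | Br[Mg]CCC1OCCO1 | starting material
22 | (4S,5R)-5-(tert-butyldimethylsilyloxy)-1-(1,3-dioxolan-2-yl)-4-[(E)-3-methyl-5-(triisopropylsilyloxy)pent-3-enyl]non-8-en-3-one | O=C(CCC1OCCO1)[C@@H](CC/C(C)=C/CO[Si](C(C)C)(C(C)C)C(C)C)[C@H](O[Si](C)(C)C(C)(C)C)CCC=C | intermediate
23 | 2-(trimethylsilyl)ethyl (2E,6R,7S)-6-(tert-butyldimethylsilyloxy)-10-(1,3-dioxolan-2-yl)-7-[(E)-3-methyl-5-(triisopropylsilyloxy)pent-3-enyl]-8-oxodec-2-enoate | O=C(CCC1OCCO1)[C@@H](CC/C(C)=C/CO[Si](C(C)C)(C(C)C)C(C)C)[C@H](O[Si](C)(C)C(C)(C)C)CC/C=C/C(=O)OCC[Si](C)(C)C | intermediate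
24 | 2-(trimethylsilyl)ethyl (2E,6R,7R)-6-(tert-butyldimethylsilyloxy)-10-(1,3-dioxolan-2-yl)-8-methylidene-7-[(E)-3-methyl-5-(triisopropylsilyloxy)pent-3-enyl]dec-2-enoate | C=C(CCC1OCCO1)[C@@H](CC/C(C)=C/CO[Si](C(C)C)(C(C)C)C(C)C)[C@H](O[Si](C)(C)C(C)(C)C)CC/C=C/C(=O)OCC[Si](C)(C)C | intermediate
25 | 2-(trimethylsilyl)ethyl (2E,6R,7R)-6-(tert-butyldimethylsilyloxy)-8-methylidene-7-[(E)-3-methyl-5-(triisopropylsilyloxy)pent-3-enyl]-11-oxoundec-2-enoate | C=C(CCC=O)[C@@H](CC/C(C)=C/CO[Si](C(C)C)(C(C)C)C(C)C)[C@H](O[Si](C)(C)C(C)(C)C)CC/C=C/C(=O)OCC[Si](C)(C)C | intermediate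
26 | C10 tertiary radical from 25 (not isolated) | C[C](CCC=O)[C@@H](CC/C(C)=C/CO[Si](C(C)C)(C(C)C)C(C)C)[C@H](O[Si](C)(C)C(C)(C)C)CC/C=C/C(=O)OCC[Si](C)(C)C | intermediate
27 | ring B ester enolate after C5–C10 closure (not isolated; iron counter-ion omitted) | [O-]C(OCC[Si](C)(C)C)=C[C@@H]1CC[C@@H](O[Si](C)(C)C(C)(C)C)[C@H](CC/C(C)=C/CO[Si](C(C)C)(C(C)C)C(C)C)[C@@]1(C)CCC=O | intermediate
28 | 2-(trimethylsilyl)ethyl 8α-(tert-butyldimethylsilyloxy)-3β-hydroxy-15-(triisopropylsilyloxy)-17,19-dinorlabd-13E-en-18-oate | CC(C)(C)[Si](C)(C)O[C@@H]1CC[C@@H]2[C@](C)(CC[C@H](O)[C@H]2C(=O)OCC[Si](C)(C)C)[C@H]1CC/C(C)=C/CO[Si](C(C)C)(C(C)C)C(C)C | intermediate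
29 | C3 mesylate of 28 (not isolated) | CC(C)(C)[Si](C)(C)O[C@@H]1CC[C@@H]2[C@](C)(CC[C@H](OS(C)(=O)=O)[C@H]2C(=O)OCC[Si](C)(C)C)[C@H]1CC/C(C)=C/CO[Si](C(C)C)(C(C)C)C(C)C | intermediate
30 | 2-(trimethylsilyl)ethyl 8α-(tert-butyldimethylsilyloxy)-15-(triisopropylsilyloxy)-17,19-dinorlabda-3,13E-dien-18-oate | CC(C)(C)[Si](C)(C)O[C@@H]1CC[C@@H]2[C@](C)(CCC=C2C(=O)OCC[Si](C)(C)C)[C@H]1CC/C(C)=C/CO[Si](C(C)C)(C(C)C)C(C)C | intermediate
31 | lithium C4 ester enolate from 30 (not isolated) | CC(C)(C)[Si](C)(C)O[C@@H]1CC[C@@H]2[C@](C)(CCCC2=C(O[Li])OCC[Si](C)(C)C)[C@H]1CC/C(C)=C/CO[Si](C(C)C)(C(C)C)C(C)C | intermediate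
32 | 2-(trimethylsilyl)ethyl 8α-(tert-butyldimethylsilyloxy)-15-(triisopropylsilyloxy)-17-norlabd-13E-en-19-oate | CC(C)(C)[Si](C)(C)O[C@@H]1CC[C@@H]2[C@](C)(CCC[C@]2(C)C(=O)OCC[Si](C)(C)C)[C@H]1CC/C(C)=C/CO[Si](C(C)C)(C(C)C)C(C)C | intermediate
33 | 2-(trimethylsilyl)ethyl 8α,15-dihydroxy-17-norlabd-13E-en-19-oate | O[C@@H]1CC[C@@H]2[C@](C)(CCC[C@]2(C)C(=O)OCC[Si](C)(C)C)[C@H]1CC/C(C)=C/CO | intermediate
34 | oleic acid | CCCCCCCC/C=C\CCCCCCCC(=O)O | starting material
35 | 2-(trimethylsilyl)ethyl 8α-hydroxy-15-[(Z)-octadec-9-enoyloxy]-17-norlabd-13E-en-19-oate | O[C@@H]1CC[C@@H]2[C@](C)(CCC[C@]2(C)C(=O)OCC[Si](C)(C)C)[C@H]1CC/C(C)=C/COC(=O)CCCCCCC/C=C\CCCCCCCC | intermediate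
36 | 2-(trimethylsilyl)ethyl 15-[(Z)-octadec-9-enoyloxy]-8-oxo-17-norlabd-13E-en-19-oate | O=C1CC[C@@H]2[C@](C)(CCC[C@]2(C)C(=O)OCC[Si](C)(C)C)[C@H]1CC/C(C)=C/COC(=O)CCCCCCC/C=C\CCCCCCCC | intermediate
37 | 2-(trimethylsilyl)ethyl 15-[(Z)-octadec-9-enoyloxy]labda-8(17),13E-dien-19-oate | C=C1CC[C@@H]2[C@](C)(CCC[C@]2(C)C(=O)OCC[Si](C)(C)C)[C@H]1CC/C(C)=C/COC(=O)CCCCCCC/C=C\CCCCCCCC | intermediate
38 | 15-[(Z)-octadec-9-enoyloxy]labda-8(17),13E-dien-19-oic acid | C=C1CC[C@@H]2[C@](C)(CCC[C@]2(C)C(=O)O)[C@H]1CC/C(C)=C/COC(=O)CCCCCCC/C=C\CCCCCCCC | target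

**Totals**
Total step count: 22. Longest linear sequence: 21 steps (steps 1–6, then 8–22; step 7 is a one-step side branch).

**Steps most likely to fail**

Step 15 (key step). The cascade may be interrupted: the ester enolate may be protonated by the alcohol solvent before it closes onto the aldehyde, the aldehyde may be reduced, or the facial control at C10 in the radical closure may be incomplete. The fallback makes the C3–C4 ring closure a separate, polar event. It sets out from 24: under the same iron-hydride conditions (Fe(acac)3, PhSiH3, EtOH, 60 °C), with the aldehyde still masked, 24 should undergo only the reductive 6-exo cyclisation to the monocyclic ring B ester F1, at which stage C10 epimers can be separated. F1 is treated with LiN(i-Pr)2 (2.2 equiv) and ClP(O)(OEt)2 (O-phosphorylation of the ester enolate, then 1,3-phosphorus migration) to give the α-phosphono ester F2. PPTS in wet acetone unmasks the aldehyde F3, and LiCl/DBU in MeCN closes ring A by an intramolecular Horner–Wadsworth–Emmons reaction that forms C3=C4. The fallback comes back to the route at 30.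

Step 17. Over-reduction under the dissolving-metal conditions (ester carbonyl or allylic C–O cleavage), or protonation of the enolate instead of methylation, would erode the step. The fallback separates reduction and alkylation. It sets out from 30: SmI2 with HMPA and t-BuOH in THF should reduce only the conjugated double bond to the saturated ester F4 (C4 epimers), and F4 is then deprotonated with LiN(i-Pr)2 at −78 °C and methylated with MeI, the electrophile again entering the α face. It comes back at 32.

Step 13. Methylenation of the hindered α-branched ketone may be slow, allowing epimerisation at C9 or β-elimination of the silyloxy group. The fallback is a two-stage Peterson olefination. It sets out from 23: Me3SiCH2Li with CeCl3 in THF at −78 °C should add to the ketone and not the ester to give the β-hydroxysilane F5, and KH in THF then triggers syn-elimination. It comes back at 24.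

**Further compounds**
F1 | step 15 | 2-(trimethylsilyl)ethyl ring B monocyclic ester from reductive cyclisation of 24 (dioxolane intact) | C[Si](C)(C)CCOC(=O)C[C@@H]1CC[C@@H](O[Si](C)(C)C(C)(C)C)[C@H](CC/C(C)=C/CO[Si](C(C)C)(C(C)C)C(C)C)[C@@]1(C)CCC2OCCO2
F2 | step 15 | α-(diethoxyphosphoryl) ester from F1 (C4 epimers) | C[Si](C)(C)CCOC(=O)C(P(=O)(OCC)OCC)[C@@H]1CC[C@@H](O[Si](C)(C)C(C)(C)C)[C@H](CC/C(C)=C/CO[Si](C(C)C)(C(C)C)C(C)C)[C@@]1(C)CCC2OCCO2
F3 | step 15 | phosphono ester aldehyde from F2 | C[Si](C)(C)CCOC(=O)C(P(=O)(OCC)OCC)[C@@H]1CC[C@@H](O[Si](C)(C)C(C)(C)C)[C@H](CC/C(C)=C/CO[Si](C(C)C)(C(C)C)C(C)C)[C@@]1(C)CCC=O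
F4 | step 17 | 2-(trimethylsilyl)ethyl 8α-(tert-butyldimethylsilyloxy)-15-(triisopropylsilyloxy)-17,19-dinorlabd-13E-en-18-oate (saturated; C4 epimers) | CC(C)(C)[Si](C)(C)O[C@@H]1CC[C@@H]2[C@](C)(CCC[C@H]2C(=O)OCC[Si](C)(C)C)[C@H]1CC/C(C)=C/CO[Si](C(C)C)(C(C)C)C(C)C
F5 | step 13 | β-hydroxysilane from addition of Me3SiCH2Li to 23 (C10 epimers) | C[Si](C)(C)CC(O)(CCC1OCCO1)[C@@H](CC/C(C)=C/CO[Si](C(C)C)(C(C)C)C(C)C)[C@H](O[Si](C)(C)C(C)(C)C)CC/C=C/C(=O)OCC[Si](C)(C)C
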